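The route rests on one disconnection: the C6–O bond, made by conjugate addition within an achiral p-quinol. In that dienone C1 (bearing OH and the C7H2OBz arm) lies on a mirror plane between two identical enone arms, C2=C3 and C6=C5, which share the C4 carbonyl. A boronic acid hung on the C1 hydroxyl delivers its second oxygen to C6 of one arm under a chiral aminothiourea. This single operation closes a cis-fused dioxaborolane on the six-membered ring, sets C1 and C6 together, and leaves the other arm as the C2=C3 alkene of the target. The precursor, 4-(benzoyloxymethyl)-4-hydroxycyclohexa-2,5-dienone, comes in two steps from 4-hydroxybenzyl alcohol. C5 and C4 follow by substrate control.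

Key step: step 3

Numbering and faces, used for all compounds: C1 is the ring carbon with O and C7H2OBz, C2=C3 is the alkene, C4 the CH–OBz carbon, C5 and C6 the CH–O carbons (C6 next to C1). α is the ring face that carries the C1 and C6 oxygens and β is the other face. The target has O1 α, O6 α, O5 β, O4 β, which is (1S,4R,5S,6S).

The arm that a cinchona thiourea selects on this dienone cannot be predicted with certainty. The route is written for the pseudo-enantiomer, quinidine- or quinine-derived, that delivers (1S,6S)-7 in a test run.

Step 1
Reactants: 1 4-hydroxybenzyl alcohol; 2 benzoic acid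
Product: 3 4-hydroxybenzyl benzoate
Conditions: PPh3, DIAD, THF, 0 °C → rt
Reagents that add atoms: none
Why: Mitsunobu esterification, in which only the alcohol oxygen becomes an oxyphosphonium leaving group and only the carboxylic acid is acidic enough to be the partner, so the benzylic ester should form with the phenol left free, the absence of base avoids 1,6-elimination of benzoate to the p-quinone methide, and no stereocentre is created.

Step 2
Reactants: 3 4-hydroxybenzyl benzoate
Product: 4 4-(benzoyloxymethyl)-4-hydroxycyclohexa-2,5-dienone (achiral p-quinol)
Conditions: PhI(OAc)2, MeCN–H2O (3:1), 0 °C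
Reagents that add atoms: water, O
Why: Iodine(III)-mediated oxidative dearomatisation of a para-substituted phenol, in which the aryloxy-λ3-iodane collapses with loss of iodobenzene while water attacks the para carbon (C1), giving the cross-conjugated 4-hydroxydienone, which is achiral because its two arms are identical.

Step 3
Reactants: 4 4-(benzoyloxymethyl)-4-hydroxycyclohexa-2,5-dienone; 5 phenylboronic acid
Product: 7 cis-fused cyclic phenylboronate (1,3,2-dioxaborolane across O1 and O6) of [(1S,6S)-1,6-dihydroxy-4-oxocyclohex-2-en-1-yl]methyl benzoate, via boronic hemiester 6 (not isolated)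
Conditions: 3,5-bis(trifluoromethyl)phenyl thiourea of 9-amino(9-deoxy)epi-quinidine or of 9-amino(9-deoxy)epi-quinine (10–20 mol %, one pseudo-enantiomer, chosen for the required arm), 4 Å MS, toluene, rt
Reagents that add atoms: none
Why: Phenylboronic acid condenses reversibly with the tertiary C1 hydroxyl (the sieves take up the water) to give hemiester 6, whose remaining B–OH is made nucleophilic by the quinuclidine nitrogen of the catalyst while the thiourea hydrogen-bonds to the C4 carbonyl, so that this oxygen adds to C6 in a conjugate sense and C5 is then protonated. The closest known reaction types are the aminothiourea-catalysed oxa-Michael addition of boronic acid hemiesters of γ-hydroxy enones and the cinchona-thiourea hetero-Michael desymmetrisation of 4-hydroxycyclohexadienones. The 1,3,2-dioxaborolane ring (O–B–O–C6–C1) closes in the 5-exo-trig mode, since the C6=C5 bond that is attacked lies outside the new ring. C6 is controlled by the tether, because an O–B–O bridge anchored on the C1 oxygen can reach only the ring face that carries this oxygen and therefore gives the cis C1,C6 relation, whereas C1 becomes stereogenic in the same event and its configuration, like the absolute sense at C6, is decided by which enantiotopic arm the chiral catalyst activates. The step needs arm selectivity (catalyst), a single addition (after closure boron has no OH left and the C1 oxygen is tied up, so the second arm stays as the C2=C3 enone) and one defined site for boron (the C7 oxygen is already acylated, so no 1,2-diol boronate can compete). As oxa-Michael additions are reversible, the reaction is kept at or below room temperature and worked up at full conversion so that the enantiomeric purity should not erode.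

Step 4
Reactants: 7 cis-fused cyclic phenylboronate
Product: 9 1,6-O-isopropylidene ketal of [(1S,6S)-1,6-dihydroxy-4-oxocyclohex-2-en-1-yl]methyl benzoate, via free cis-diol 8 (not isolated)
Conditions: pinacol, CH2Cl2, rt; then Me2C(OMe)2, PPTS (cat.), rt
Reagents that add atoms: 2,2-dimethoxypropane, COC(C)(C)OC
Why: Boronic ester transesterification followed by acid-catalysed transketalisation, in which pinacol forms the more stable boronate and frees the cis-diol, which is trapped at once as the five-membered isopropylidene ketal under conditions too mild for retro-oxa-Michael cleavage, so C1 and C6 are untouched.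

Step 5
Reactants: 9 isopropylidene ketal enone
Product: 10 (1S,6S) C4-O-TBS dienol ether of 9 (double bonds C2=C3 and C4=C5)
Conditions: TBSOTf, Et3N, CH2Cl2, −78 → 0 °C
Reagents that add atoms: tert-butyldimethylsilyl triflate, CC(C)(C)[Si](C)(C)OS(=O)(=O)C(F)(F)F
Why: Soft enolisation (silyl triflate/tertiary amine) to a cross-conjugated silyl dienol ether, in which C5 carries the only enolisable hydrogens because C1 is quaternary, no free enolate is formed, and the pseudo-equatorial C6–O bond of the cis-fused ketal overlaps poorly with the π system, all of which should suppress β-elimination of O6.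

Step 6
Reactants: 10 C4-O-TBS dienol ether
Product: 12 (1S,5S,6S) enone carrying a β-OTBS group at C5 (trans to O6) with the 1,6-ketal in place, via silyloxy epoxide 11 (not isolated)
Conditions: mCPBA, CH2Cl2, −20 → 0 °C
Reagents that add atoms: mCPBA, O=C(OO)c1cccc(Cl)c1
Why: Rubottom oxidation, in which the peracid epoxidises the electron-rich C4=C5 enol ether bond rather than C2=C3, from the β face opposite to the dioxolane as is usual for cis-cyclohexadienediol ketals, and the silyloxy epoxide opens with a 1,4-silyl shift to the α-silyloxy enone, which sets C5–O trans to C6–O and leaves it already protected.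

Step 7
Reactants: 12 C5 β-silyloxy enone
Product: 13 (1S,4S,5R,6S) allylic alcohol with C4–OH α (trans to the C5 β-OTBS)
Conditions: NaBH4, CeCl3·7H2O, MeOH, −78 °C
Reagents that add atoms: none
Why: Luche reduction, in which the cerium-modified borohydride adds 1,2 to the enone and axial attack from the β face (away from the ketal, with the C5 silyl ether equatorial) should give the pseudo-equatorial α-alcohol, trans to the C5 oxygen.

Step 8
Reactants: 13 C4 α-allylic alcohol; 2 benzoic acid
Product: 14 (1S,4R,5R,6S) C4 β-benzoate (cis to the C5 β-OTBS) with ketal and silyl ether in place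
Conditions: PPh3, DIAD, toluene, 0 °C → rt
Reagents that add atoms: none
Why: Mitsunobu reaction, in which SN2 displacement of the oxyphosphonium group by benzoate inverts C4 and installs the ester of the target in the same operation, giving C4–OBz β and cis to the C5 oxygen, while SN2′ attack at C2 is disfavoured by the neighbouring quaternary C1.

Step 9
Reactants: 14 protected dibenzoate
Product: 15 [(1S,4R,5S,6S)-4-(benzoyloxy)-1,5,6-trihydroxycyclohex-2-en-1-yl]methyl benzoate (CNP0217467.1)
Conditions: TFA–H2O (9:1), 0 °C → rt
Reagents that add atoms: none
Why: Acid hydrolysis of the isopropylidene ketal and acid solvolysis of the secondary TBS ether in one operation, acid being chosen instead of fluoride or base because the cis C4-benzoate/C5-hydroxyl pair would be prone to base-induced acyl migration, and no stereocentre is affected.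

Compound list
1 | 4-hydroxybenzyl alcohol | OCc1ccc(O)cc1 | starting material
2 | benzoic acid | O=C(O)c1ccccc1 | starting material
3 | 4-hydroxybenzyl benzoate | O=C(OCc1ccc(O)cc1)c1ccccc1 | intermediate
4 | 4-(benzoyloxymethyl)-4-hydroxycyclohexa-2,5-dienone (achiral p-quinol) | O=C1C=CC(O)(COC(=O)c2ccccc2)C=C1 | intermediate
5 | phenylboronic acid | OB(O)c1ccccc1 | starting material
6 | phenylboronic hemiester of 4 at the C1 oxygen (achiral, formed in the flask) | O=C1C=CC(OB(O)c2ccccc2)(COC(=O)c2ccccc2)C=C1 | intermediate
7 | cis-fused cyclic phenylboronate of [(1S,6S)-1,6-dihydroxy-4-oxocyclohex-2-en-1-yl]methyl benzoate | O=C(OC[C@]1(OB(c2ccccc2)O3)[C@@H]3CC(=O)C=C1)c1ccccc1 | intermediate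
8 | [(1S,6S)-1,6-dihydroxy-4-oxocyclohex-2-en-1-yl]methyl benzoate (cis-diol, formed in the flask) | O=C(OC[C@@]1(O)C=CC(=O)C[C@@H]1O)c1ccccc1 | intermediate
9 | 1,6-O-isopropylidene ketal of 8, (1S,6S) | O=C(OC[C@@]1(OC2(C)C)C=CC(=O)C[C@@H]1O2)c1ccccc1 | intermediate
10 | C4-O-TBS dienol ether of 9, (1S,6S), C2=C3 and C4=C5 | O=C(OC[C@@]1(OC2(C)C)C=CC(O[Si](C)(C)C(C)(C)C)=C[C@@H]1O2)c1ccccc1 | intermediate
11 | β-face C4,C5-epoxide of 10 with OTBS on C4 (formed in the flask) | O=C(OC[C@@]1(OC2(C)C)C=C[C@@]3(O[Si](C)(C)C(C)(C)C)O[C@H]3[C@@H]1O2)c1ccccc1 | intermediate
12 | (1S,5S,6S) C5 β-OTBS enone, 1,6-ketal | O=C(OC[C@@]1(OC2(C)C)C=CC(=O)[C@@H](O[Si](C)(C)C(C)(C)C)[C@@H]1O2)c1ccccc1 | intermediate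
13 | (1S,4S,5R,6S) allylic alcohol, C4–OH α, C5 β-OTBS, 1,6-ketal | O=C(OC[C@@]1(OC2(C)C)C=C[C@H](O)[C@@H](O[Si](C)(C)C(C)(C)C)[C@@H]1O2)c1ccccc1 | intermediate
14 | (1S,4R,5R,6S) C4 β-benzoate, C5 β-OTBS, 1,6-ketal | O=C(OC[C@@]1(OC2(C)C)C=C[C@@H](OC(=O)c3ccccc3)[C@@H](O[Si](C)(C)C(C)(C)C)[C@@H]1O2)c1ccccc1 | intermediate
15 | [(1S,4R,5S,6S)-4-(benzoyloxy)-1,5,6-trihydroxycyclohex-2-en-1-yl]methyl benzoate | O=C(OC[C@@]1(O)C=C[C@@H](OC(=O)c2ccccc2)[C@@H](O)[C@@H]1O)c1ccccc1 | target

Total step count: 9. Longest linear sequence: 9 steps (1 → 15).

Steps most likely to fail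

Step 3. The catalyst may discriminate poorly between the two enantiotopic arms. Hemiester formation at the hindered tertiary hydroxyl may be slow. Reversible addition may erode the enantiomeric purity, and the amine may induce benzoyl transfer from O7. The fallback sets out from 4 and replaces the boron tether and base catalysis by a carbon tether and Brønsted acid catalysis. Compound 4 is treated with 4-methoxybenzaldehyde and a chiral BINOL-derived phosphoric acid (toluene, rt). This is the known acetalisation/oxa-Michael cascade of p-quinols, in which the hemiacetal hydroxyl adds to one arm. It should give the cis-fused 4-methoxybenzylidene acetal F1 (aryl group expected exo; this centre is lost later). Mild hydrolysis (catalytic TFA in wet CH2Cl2, 0 °C) frees diol 8. Ketalisation of 8 with Me2C(OMe)2/PPTS brings the material back to the route at 9.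

Step 5. The C6 oxygen may be lost by β-elimination during enolisation, which opens the dioxolane and returns a dienone. The silyl triflate may also attack the ketal. The fallback sets out from 9 and avoids any C4 enol derivative. Luche reduction should give the C5-unsubstituted allylic alcohol F2 (its C4 configuration is of no consequence). Acetylation (Ac2O, pyridine) gives the allylic acetate F3. Palladium-catalysed 1,4-elimination (Pd(PPh3)4, Et3N, THF, reflux) gives the cyclohexadiene ketal F4. Catalytic osmylation (OsO4, NMO, acetone–H2O) should attack the less hindered C4=C5 bond, remote from the quaternary C1, on the β face opposite to the ketal. This gives the C4,C5 β,β-cis-diol F5. Trimethyl orthobenzoate with catalytic CSA converts F5 into the cyclic orthobenzoate F6. Aqueous TFA should then open the orthoester to the ester of the pseudo-axial oxygen (O4), as is usual for cyclic orthoesters on six-membered rings. The same treatment hydrolyses the ketal, so the material comes back to the route at 15.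

Step 8. The alkoxyphosphonium ion may form slowly at a carbinol flanked by the silyl ether. Elimination towards a diene may compete, and partial ionisation may cause loss of stereochemical fidelity. The fallback sets out from 13 and separates activation from displacement. MsCl/Et3N (CH2Cl2, −20 °C) gives the C4 α-mesylate F7. This is displaced with inversion by caesium benzoate with 18-crown-6 in toluene, and the material comes back to the route at 14.

Further compounds
F1 | step 3 | cis-fused 1,6-O-(4-methoxybenzylidene) acetal of 8, aryl exo | O=C(OC[C@@]1(O[C@@H]2c3ccc(OC)cc3)C=CC(=O)C[C@@H]1O2)c1ccccc1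
F2 | step 5 | C4 α-allylic alcohol from 9 (C5 is CH2), 1,6-ketal | O=C(OC[C@@]1(OC2(C)C)C=C[C@H](O)C[C@@H]1O2)c1ccccc1
F3 | step 5 | C4 α-allylic acetate of F2 | O=C(OC[C@@]1(OC2(C)C)C=C[C@H](OC(C)=O)C[C@@H]1O2)c1ccccc1
F4 | step 5 | (1S,6S) cyclohexa-2,4-diene 1,6-ketal | O=C(OC[C@@]1(OC2(C)C)C=CC=C[C@@H]1O2)c1ccccc1
F5 | step 5 | C4,C5 β,β-cis-diol, 1,6-ketal | O=C(OC[C@@]1(OC2(C)C)C=C[C@@H](O)[C@@H](O)[C@@H]1O2)c1ccccc1
F6 | step 5 | C4,C5 cyclic methyl orthobenzoate of F5 (orthoester carbon undefined, of no consequence) | O=C(OC[C@@]1(OC2(C)C)C=C[C@H]3OC(OC)(c4ccccc4)O[C@H]3[C@@H]1O2)c1ccccc1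
F7 | step 8 | C4 α-mesylate of 13 | O=C(OC[C@@]1(OC2(C)C)C=C[C@H](OS(C)(=O)=O)[C@@H](O[Si](C)(C)C(C)(C)C)[C@@H]1O2)c1ccccc1
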